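In the grey run Z climbs while L goes in, stands at 51.0% when the feed stops at 15.0 min, and then fades; that fading gives the number to carry.

in all of them: L 0.80 M (fed, over 15 min)
- grey: E 1.5 equiv; J 0.20 M; run made earlier; the fed solution adds 0.10 times the starting volume
- red: E 1.5 equiv; J 0.30 M; run made earlier; the fed solution adds 0.10 times the starting volume
- teal: E 2.2 equiv; J 0.40 M; run made earlier; the fed solution adds 0.10 times the starting volume
- flask: E 1.50 equiv; J 0.400 M; the fed solution adds 0.10 times the starting volume; time 2.5 h

| run | time / min | Z / % |
|---|---|---|
| grey | 4.00 | 17.5 |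
| grey | 8.00 | 33.2 |
| grey | 15.0 | 51.0 |
| grey | 30.0 | 24.7 |
| grey | 60.0 | 5.0 |
| grey | 120 | 0 |
| red | 4.00 | 17.6 |
| red | 8.00 | 33.1 |
| red | 15.0 | 50.1 |
| red | 30.0 | 24.2 |
| red | 60.0 | 5.0 |
| red | 120 | 0.5 |
| teal | 4.00 | 19.7 |
| teal | 10.0 | 44.4 |
| teal | 20.0 | 46.9 |
| teal | 50.0 | 9.3 |
| teal | 120 | 0 |

(each reading ± 0.3 percentage points)

- time, not beyond 2.5 h, at which the flask holds most Z
- the amount of Z, in percent of the L charged, at that time
- the first time at which Z reaches 25%, in the same percent

- charges are per starting volume, the dose included; the dosed solution carries all of it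
- percentages count the whole charge, also what has not yet gone in

Between 30.0 min and 60.0 min the grey readings give a half-life of Z, the time in which Z halves once the feed is over, of 13.0 min, a first-order half-life. The teal run, with more E and the J of the new flask, reads 12.9 min between 20.0 min and 50.0 min.

Now the new flask in slow motion, with grey as its guide: both have the same E, though their J differs. In the first instants, at 4.00 min, the grey flask has received 26.7% of its L and shows 17.5% as Z. The red run, with more J, reads 17.6% then, and 33.1% against grey's 33.2% at 8.00 min. Interpolating the grey readings, the new flask should reach 25% near 0.0985 h.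

In the middle, the feed lasts 1.15 half-lives, so Z made early has partly faded when the feed stops.

At the end, fading at that half-life would take grey's 51.0% down to 22.9% at 30.0 min, yet the reading is higher, at 24.7%. Some L therefore still turns into Z in the grey flask after the feed, and the peak of the new flask should lie a little past 0.25 h. The reckoning here puts its height near 50.6%, the mean of the grey and red readings at the end of the feed.

The forecast, higher in the peak than this reckoning, gives 51.5% at 0.26 h and 25% at 0.098 h, in its words: “Z peaks at the end of the feed, or just after because of a small lag”.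

The flask gives 50.2% at 0.257 h and first reaches 25% at 0.0967 h. At the best time L still stands at 3.58%. From there to 1.03 h lie 3.57 half-lives, which leave 4.23%; the flask holds 4.39%.

    2 L → G (k = 0.0660 M⁻¹ s⁻¹)
    L + J → D (k = 0.00300 M⁻¹ s⁻¹)
    L + E → Z (k = 0.0230 M⁻¹ s⁻¹)
    Z → Q (k = 9.00 × 10⁻⁴ s⁻¹)

The neighbour flask with 1.6 M of J peaks at 46.0%. Taking that peak at the end of its feed, the 10.4 half-lives up to 2.5 h leave 0.0347%; that flask holds 0.0336%.

The readings are simulated from invented constants; noise was put on by code.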